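## The problem

The target is a cyclohexene with four contiguous oxygen-bearing stereocentres and, on its fully substituted alkene carbon, an enyne–diene chain ending in a tertiary alcohol. Numbering used here: C1 is the alkynyl-bearing ring carbon, C2 the ring alkene CH, C3 carries the acetate, C4 the methyl ether, C5 and C6 the free hydroxyls; the chain is C7≡C8, C9 with its exocyclic methylene C10, the C11 methylene, the E-alkene C12=C13 and the carbinol C14. The ring substituents are cis at C3/C4, trans at C4/C5 and cis at C5/C6, and the four oxygens are all different, so they must be told apart as well as placed. A cis-fused acetonide across C5/C6 closes one ring face and can steer a syn-dihydroxylation of a C3=C4 double bond to the other face, which gives the C4/C5 trans relation. The opposite order is weak: C3 and C6 are each cis to an oxygenated neighbour, whereas hydride reduction of a ring ketone beside an alkoxy group normally gives the trans alcohol. The chain has no stereocentre, only the E double bond, so a geometrically defined reagent can bring it in. Fragile points are the allylic acetate at C3 (ionised by zerovalent palladium, cleaved by base), the doubly allylic C11 (base), the tertiary allylic alcohol at C14 (acid) and the conjugated enyne. The enabling feature is that C10, C9 and C11 form an allyl unit substituted at its centre and flanked by an sp carbon (C8) and an sp2 carbon (C12): these three carbons are propadiene, and both flanking bonds can be made in one palladium cycle.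

## Retrosynthesis

**24 from 23 from 22.** No skeletal bond is cut. Target 24 comes from acetonide 23 by hydrolysis of the dioxolane, and 23 from alcohol 22 by acetylating its only secondary hydroxyl. The acetate is placed after the palladium step because a secondary allylic acetate is itself a substrate for zerovalent palladium and would restrict the base. The price is one more step on advanced material, and both reactions must spare the tertiary allylic alcohol.

**22 from 18, 21 and 20.** The cut removes C8–C9 and C11–C12 together. The neighbouring cuts are weaker: cutting only C7–C8 needs a separately made 2-bromo-1,4-diene, and cutting C1–C7 needs a volatile, unstable terminal dienyne. The three-component cut reduces the whole chain to propadiene 21 and boronate 20, and the ring to bromoalkyne 18, which has no chain carbons at all. The forward reaction must let allene insertion run ahead of transmetalation.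

**20 from 19; 18 from 17 from 16.** Boronate 20 is one C–B bond away from alkynol 19, by anti-Markovnikov syn addition. Bromoalkyne 18 comes from terminal alkyne 17 by C–Br formation, and 17 from the doubly silylated 16 by one fluoride treatment that frees both the C3 hydroxyl and the alkyne.

**16 from 15 from 14.** These cuts are the O–CH3 bond at C4 and the O–Si bond at C3. Diol 14 has two secondary hydroxyls that differ in crowding: C3–OH is allylic and open, C4–OH is wedged against the dioxolane. Silylating the open one first (15) and methylating the hindered one without base (16) separates them. Direct monoacetylation would be shorter but less sure, and the acetate would then have to pass through the palladium step.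

**14 from 13.** Both C–O bonds at C3 and C4 are cut back to the C3=C4 double bond of diene 13. A syn-dihydroxylation anti to the acetonide gives the cis C3/C4 and trans C4/C5 relations in one step. This is preferred to making C3 or C6 by ketone reduction, for the reason given above. The forward step must choose the disubstituted C3=C4 bond over the alkynyl-substituted C1=C2 bond.

**13 from 11 and 12; 11 from 9.** The C1–C7 bond is cut to dienyl triflate 11 and silylacetylene 12, and 11 is the enol sulfonate of ketone 9. A 2-iodoenone route would need the carbonyl at C6 and a later cis-selective reduction. Here the carbonyl sits at C1, where no stereocentre is needed.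

**9 from 8 from 7 from 6.** Ketone 9 is the oxidised form of cyclohexenol 8. The ring is opened at C3=C4 to diene 7, and 7 at C1–C2 to aldehyde 6 and an allyl nucleophile. The carbinol formed at C1 is later oxidised, so its configuration is irrelevant.

**6 from 5 from 4 from 2 from 1.** Aldehyde 6 is the oxidised form of alcohol 5, the methylenation product of lactol 4. Lactol 4 results from periodate cleavage of acetonide 2, made from L-arabinose 1. Arabinose C3 and C4 become C5 and C6 of the target with the correct absolute configuration, C5 becomes C1, C2 becomes C4 (re-oxygenated later) and C1 is excised.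

## Roads not taken

**Alternative 1:** The ring is traced to an achiral 2-alkynyl quinone monoketal A1 that already carries the chain, and the cut is the pair of C–O bonds at C4 and C5. In the forward step a tartrate-modified nucleophilic epoxidation (a hindered hydroperoxide anion made with NaN(SiMe3)2 beside a dialkyl tartrate) would attack the unsubstituted enone bond and give the cis-epoxy ketone A2 as one enantiomer.
- Merits: chirality comes from a cheap tartrate, the ring is reached in very few steps from an aromatic precursor, and methanol opening at C4 with inversion would give the trans C4–OMe/C5–OH pair directly.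
- Weak points: only two of the four centres are set. C3 (masked as the ketal) and C6 remain carbonyl carbons and must each be reduced cis to an oxygenated neighbour, the sense that small hydrides disfavour. Methanolysis must choose C4 over C5. The chain's doubly allylic methylene and tertiary allylic alcohol must pass through strongly basic peroxide and later acid.
- Comparison: on length this road is clearly better, perhaps half the steps. The chosen plan sets against it four ring centres fixed by steps whose facial sense is not in doubt (sugar carbons in 4, anti dihydroxylation to 14) and a chain that meets only three mild steps.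

**Alternative 2:** The cut is C5–C6, back to the Z-configured ynenal dialdehyde A3. SmI2 with tert-butanol would couple the two aldehyde carbons and give the cis-diol A4, closing the ring and setting both carbinols at once.
- Merits: ring and two stereocentres in one step; cis-diols are the normal outcome of such pinacol closures, and the new C5 hydroxyl should fall trans to the C4 methoxy group.
- Weak points: the C6 aldehyde of A3 is conjugated through C1=C2 to the alkyne, so single-electron reduction gives a delocalised ketyl that can couple at carbon, reduce the enyne or lose the Z geometry needed for closure. The α-methoxy aldehyde can expel methoxide on reduction. A3 itself, with two stereocentres and a Z-trisubstituted enal, needs a long synthesis. A4 still requires a silyl-to-acetate exchange under temporary diol protection.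
- Comparison: this road is more convergent in its ring-forming event and equal in C5/C6 relative control. The chosen plan sets against it that no single-electron reductant meets the enyne and that its stereochemical arguments rest on precedent.

**Alternative 3:** The cut is C2–C3, back to a galacto-configured hex-5-enopyranoside A5. Catalytic Hg(OCOCF3)2 in aqueous acetone would bring about oxymercuration, hemiacetal opening and intramolecular aldol closure to the β-hydroxy ketone A6.
- Merits: C4, C5 and C6, the methyl ether and the acetonide all come straight from a cheap hexose, the carbocyclisation is well established, and the C1 ketone is a handle for the alkyne. In cost of starting material and in having all four oxygens in place early it is as good as or better than the chosen plan.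
- Weak points: turning the C1 ketone of A6 into the C1=C2 enol sulfonate needs a C2 carbanion β to the C3 oxygen, and the usual fate of such β-hydroxy ketones is elimination to the enone. Enolisation could also go toward C6. The acetonide must survive aqueous acidic mercury conditions. The C3 carbinol depends on 1,3-induction in the aldol step.
- Comparison: the chosen plan has a related hazard in step 8, where vinylogous loss of the C5 oxygen would aromatise the ring. There, however, the proton removed is doubly activated, and the C3/C4 oxygens are added only after the C1 substituent is in place. The chosen plan pays with more steps and a diol differentiation (14 to 16) that Alternative 3 gets from the sugar.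

Key step: step 16

Remark on the chemistry: compounds 2, 4, 7 and 8 are used as mixtures at the hemiacetal or carbinol carbon, which is removed in steps 2, 3 and 7; that centre is left open in their SMILES.

## Route

Step 1
Reactants: 1 L-arabinose
Product: 2 3,4-O-isopropylidene-L-arabinopyranose
Conditions: Me2C(OMe)2, TsOH·H2O (cat.), DMF, rt
Reagents that add atoms: 2,2-dimethoxypropane, COC(C)(C)OC
Why: Acid-catalysed acetal exchange under thermodynamic control; in the pyranose only O3 and O4 are cis-vicinal ring hydroxyls, so the dioxolane forms there and leaves the hemiacetal and C2 hydroxyls free. No stereocentre is created.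

Step 2
Reactants: 2 3,4-O-isopropylidene-L-arabinopyranose
Product: 4 2,3-O-isopropylidene-L-erythrofuranose, via formate ester 3 (not isolated)
Conditions: NaIO4, H2O, 0 °C → rt; then Na2CO3, rt
Reagents that add atoms: none
Why: Malaprade glycol cleavage of the only free vicinal diol (hemiacetal OH and C2–OH) gives aldehyde formate 3; carbonate hydrolysis of the formate frees the primary hydroxyl, which closes to the lactol. The two acetonide carbons are untouched and become C5 and C6 of the target.

Step 3
Reactants: 4 2,3-O-isopropylidene-L-erythrofuranose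
Product: 5 [(4S,5R)-2,2-dimethyl-5-vinyl-1,3-dioxolan-4-yl]methanol
Conditions: Ph3PCH3Br, KOt-Bu, THF, 0 °C → rt
Reagents that add atoms: methyltriphenylphosphonium bromide, C[P+](c1ccccc1)(c1ccccc1)c1ccccc1.[Br-]
Why: Wittig methylenation of the hydroxy aldehyde in equilibrium with the lactol, a standard reaction of acetonide-protected tetrose lactols; excess ylide is used because the hydroxyl consumes one equivalent.

Step 4
Reactants: 5 [(4S,5R)-2,2-dimethyl-5-vinyl-1,3-dioxolan-4-yl]methanol
Product: 6 (4R,5R)-2,2-dimethyl-5-vinyl-1,3-dioxolane-4-carbaldehyde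
Conditions: PhI(OAc)2, TEMPO (10 mol%), CH2Cl2, rt
Reagents that add atoms: none
Why: TEMPO-catalysed oxidation stops at the aldehyde and is neutral, so the cis-disposed, epimerisable α-alkoxy aldehyde is not equilibrated; 6 is used crude.

Step 5
Reactants: 6 (4R,5R)-2,2-dimethyl-5-vinyl-1,3-dioxolane-4-carbaldehyde
Product: 7 1-[(4S,5R)-2,2-dimethyl-5-vinyl-1,3-dioxolan-4-yl]but-3-en-1-ol (both carbinol epimers)
Conditions: CH2=CHCH2MgBr, Et2O, −78 °C; then H2O
Reagents that add atoms: allylmagnesium bromide, C=CC[Mg]Br
Why: Grignard addition forms the C1–C2 bond; the carbinol centre is formed as a mixture, which does not matter because it is oxidised in step 7.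

Step 6
Reactants: 7 1-[(4S,5R)-2,2-dimethyl-5-vinyl-1,3-dioxolan-4-yl]but-3-en-1-ol
Product: 8 (3aS,7aR)-2,2-dimethyl-3a,4,5,7a-tetrahydro-1,3-benzodioxol-4-ol (both C4 epimers)
Conditions: RuCl2(=CHPh)(H2IMes)(PCy3) (second-generation Grubbs catalyst, 2 mol%), CH2Cl2, 40 °C
Reagents that add atoms: none
Why: Ring-closing metathesis of a 1,7-diene forms C3=C4 and a cyclohexene cis-fused to the dioxolane with loss of ethene; free secondary hydroxyls are tolerated.

Step 7
Reactants: 8 (3aS,7aR)-2,2-dimethyl-3a,4,5,7a-tetrahydro-1,3-benzodioxol-4-ol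
Product: 9 (3aR,7aR)-2,2-dimethyl-3a,7a-dihydro-1,3-benzodioxol-4(5H)-one
Conditions: Dess–Martin periodinane, pyridine, CH2Cl2, 0 °C → rt
Reagents that add atoms: none
Why: Dess–Martin oxidation under pyridine buffer gives the β,γ-unsaturated ketone without moving the double bond into conjugation; both epimers of 8 converge.

Step 8
Reactants: 9 (3aR,7aR)-2,2-dimethyl-3a,7a-dihydro-1,3-benzodioxol-4(5H)-one
Product: 11 (3aR,7aR)-2,2-dimethyl-3a,7a-dihydro-1,3-benzodioxol-4-yl trifluoromethanesulfonate, via potassium dienolate 10 (not isolated)
Conditions: KN(SiMe3)2, THF, −78 °C; then N-(5-chloropyridin-2-yl)bis(trifluoromethanesulfonyl)imide, −78 °C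
Reagents that add atoms: N-(5-chloropyridin-2-yl)bis(trifluoromethanesulfonyl)imide, O=S(=O)(N(c1ccc(Cl)cn1)S(=O)(=O)C(F)(F)F)C(F)(F)F
Why: Kinetic enol triflate formation; the C2 methylene between carbonyl and alkene is far more acidic than the α-alkoxy C6 methine, so the base gives linear dienolate 10, which the reactive pyridyl triflimide traps on oxygen at −78 °C before vinylogous loss of the C5 oxygen can set in.

Step 9
Reactants: 11 (3aR,7aR)-2,2-dimethyl-3a,7a-dihydro-1,3-benzodioxol-4-yl trifluoromethanesulfonate; 12 ethynyl(trimethyl)silane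
Product: 13 {[(3aS,7aR)-2,2-dimethyl-3a,7a-dihydro-1,3-benzodioxol-4-yl]ethynyl}(trimethyl)silane
Conditions: Pd(PPh3)4 (5 mol%), CuI (10 mol%), Et3N, THF, rt
Reagents that add atoms: none
Why: Sonogashira coupling of an alkenyl triflate with a terminal alkyne at room temperature forms C1–C7; the silyl cap prevents double coupling and the diene is used promptly to avoid dimerisation.

Step 10
Reactants: 13 {[(3aS,7aR)-2,2-dimethyl-3a,7a-dihydro-1,3-benzodioxol-4-yl]ethynyl}(trimethyl)silane
Product: 14 (3aR,4S,5S,7aS)-2,2-dimethyl-7-[(trimethylsilyl)ethynyl]-3a,4,5,7a-tetrahydro-1,3-benzodioxole-4,5-diol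
Conditions: OsO4 (2 mol%), N-methylmorpholine N-oxide, acetone/H2O, 0 °C → rt
Reagents that add atoms: osmium tetroxide, O=[Os](=O)(=O)=O; N-methylmorpholine N-oxide, C[N+]1([O-])CCOCC1; water, O
Why: Upjohn dihydroxylation; OsO4 takes the cis-disubstituted C3=C4 bond in preference to the hindered, alkynyl-conjugated C1=C2 bond and the silylalkyne, as is known for cis-fused acetonides of 3-substituted cyclohexa-3,5-diene-1,2-diols. Both C–O bonds form on the face opposite the acetonide, which sets C3 and C4 cis to each other and C4 trans to C5.

Step 11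
Reactants: 14 (3aR,4S,5S,7aS)-2,2-dimethyl-7-[(trimethylsilyl)ethynyl]-3a,4,5,7a-tetrahydro-1,3-benzodioxole-4,5-diol
Product: 15 (3aR,4R,5S,7aS)-5-{[tert-butyl(dimethyl)silyl]oxy}-2,2-dimethyl-7-[(trimethylsilyl)ethynyl]-3a,4,5,7a-tetrahydro-1,3-benzodioxol-4-ol
Conditions: t-BuMe2SiCl, imidazole, DMF, −20 → 0 °C
Reagents that add atoms: tert-butyl(chloro)dimethylsilane, CC(C)(C)[Si](C)(C)Cl
Why: Regioselective silylation; the allylic C3 hydroxyl is flanked only by the alkene CH, whereas C4–OH lies between C3–OH and the dioxolane, so a bulky silyl chloride at low temperature takes C3–OH, as known for the distal hydroxyl of the analogous halodiol acetonides.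

Step 12
Reactants: 15 (3aR,4R,5S,7aS)-5-{[tert-butyl(dimethyl)silyl]oxy}-2,2-dimethyl-7-[(trimethylsilyl)ethynyl]-3a,4,5,7a-tetrahydro-1,3-benzodioxol-4-ol
Product: 16 tert-butyl{[(3aS,4R,5S,7aS)-4-methoxy-2,2-dimethyl-7-[(trimethylsilyl)ethynyl]-3a,4,5,7a-tetrahydro-1,3-benzodioxol-5-yl]oxy}dimethylsilane
Conditions: Me3OBF4, 1,8-bis(dimethylamino)naphthalene, CH2Cl2, 0 °C → rt
Reagents that add atoms: trimethyloxonium tetrafluoroborate, C[O+](C)C.F[B-](F)(F)F
Why: O-Methylation with an oxonium salt buffered by a non-nucleophilic amine works on hindered secondary alcohols without forming an alkoxide, so the neighbouring silyl ether cannot migrate and the acetonide is untouched.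

Step 13
Reactants: 16 tert-butyl{[(3aS,4R,5S,7aS)-4-methoxy-2,2-dimethyl-7-[(trimethylsilyl)ethynyl]-3a,4,5,7a-tetrahydro-1,3-benzodioxol-5-yl]oxy}dimethylsilane
Product: 17 (3aS,4S,5S,7aS)-7-ethynyl-4-methoxy-2,2-dimethyl-3a,4,5,7a-tetrahydro-1,3-benzodioxol-5-ol
Conditions: Bu4NF, THF, 0 °C → rt
Reagents that add atoms: none
Why: Fluoride desilylation cleaves the secondary silyl ether and the C(sp)–Si bond in one operation; methyl ether and acetonide are inert.

Step 14
Reactants: 17 (3aS,4S,5S,7aS)-7-ethynyl-4-methoxy-2,2-dimethyl-3a,4,5,7a-tetrahydro-1,3-benzodioxol-5-ol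
Product: 18 (3aS,4S,5S,7aS)-7-(bromoethynyl)-4-methoxy-2,2-dimethyl-3a,4,5,7a-tetrahydro-1,3-benzodioxol-5-ol
Conditions: N-bromosuccinimide, AgNO3 (10 mol%), acetone, rt, dark
Reagents that add atoms: N-bromosuccinimide, O=C1CCC(=O)N1Br
Why: Silver-catalysed electrophilic bromination of a terminal alkyne (silver acetylide, then bromine transfer) gives the 1-bromoalkyne under neutral conditions that leave the allylic alcohol and the ring alkene alone.

Step 15
Reactants: 19 2-methylbut-3-yn-2-ol
Product: 20 (3E)-2-methyl-4-(4,4,5,5-tetramethyl-1,3,2-dioxaborolan-2-yl)but-3-en-2-ol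
Conditions: B2pin2, CuCl (5 mol%), Xantphos (5 mol%), NaOt-Bu (10 mol%), MeOH (2 equiv), THF, rt
Reagents that add atoms: bis(pinacolato)diboron, CC1(C)OB(OC1(C)C)B1OC(C)(C)C(C)(C)O1
Why: Copper-catalysed protoboration of a terminal alkyne; syn addition of the copper–boryl species puts boron on the terminal carbon, away from the quaternary carbinol, and protonolysis by methanol gives the E-alkenyl boronate. Free hydroxyls are tolerated.

Step 16
Reactants: 18 (3aS,4S,5S,7aS)-7-(bromoethynyl)-4-methoxy-2,2-dimethyl-3a,4,5,7a-tetrahydro-1,3-benzodioxol-5-ol; 21 propadiene; 20 (3E)-2-methyl-4-(4,4,5,5-tetramethyl-1,3,2-dioxaborolan-2-yl)but-3-en-2-ol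
Product: 22 (3aS,4S,5S,7aS)-7-[(5E)-7-hydroxy-7-methyl-3-methylideneoct-5-en-1-yn-1-yl]-4-methoxy-2,2-dimethyl-3a,4,5,7a-tetrahydro-1,3-benzodioxol-5-ol
Conditions: Pd(PPh3)4 (5 mol%), K3PO4, propadiene (5 equiv), THF/H2O (10:1), sealed tube, 45 °C, slow addition of 18
Reagents that add atoms: none
Why: Proposed new method: zerovalent palladium should insert into the C(sp)–Br bond of 18 faster than into any other bond present, and propadiene then inserts into the alkynyl–palladium bond with the alkynyl group going to the central carbon, giving a 2-alkynyl-π-allyl complex of divalent palladium; base-assisted transmetalation from 20 and reductive elimination at a CH2 terminus form C11–C12 and return zerovalent palladium. The closest known reaction type is the palladium-catalysed three-component coupling of aryl or alkenyl halides with allenes and organoboron reagents, together with the known insertion of alkenes and alkynes into alkynyl–palladium bonds derived from bromoalkynes; a 1-bromoalkyne has not been used as the halide in the allene version. No ring closes and no stereocentre is formed. Propadiene is symmetrical, so the two allyl termini are equivalent and no regiochemical choice arises, and the E geometry of 20 is carried through transmetalation and reductive elimination. The selectivity that matters is insertion before transmetalation; a large excess of propadiene, slow addition of 18 and the sluggish phosphate-promoted transmetalation of a pinacol boronate should hold back direct alkynyl–alkenyl coupling and diyne formation. The π-allyl complex has no β-hydrogen, the hydroxyl groups cannot reach it across the linear alkyne, and the substrate carries no allylic ester that zerovalent palladium could ionise.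

Step 17
Reactants: 22 (3aS,4S,5S,7aS)-7-[(5E)-7-hydroxy-7-methyl-3-methylideneoct-5-en-1-yn-1-yl]-4-methoxy-2,2-dimethyl-3a,4,5,7a-tetrahydro-1,3-benzodioxol-5-ol
Product: 23 (3aS,4S,5S,7aS)-7-[(5E)-7-hydroxy-7-methyl-3-methylideneoct-5-en-1-yn-1-yl]-4-methoxy-2,2-dimethyl-3a,4,5,7a-tetrahydro-1,3-benzodioxol-5-yl acetate
Conditions: Ac2O, pyridine, CH2Cl2, 0 °C → rt
Reagents that add atoms: acetic anhydride, CC(=O)OC(C)=O
Why: Acylation of the only secondary hydroxyl (C3); without an acyl-transfer catalyst the tertiary C14 hydroxyl does not react, and C5/C6 are still masked.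

Step 18
Reactants: 23 (3aS,4S,5S,7aS)-7-[(5E)-7-hydroxy-7-methyl-3-methylideneoct-5-en-1-yn-1-yl]-4-methoxy-2,2-dimethyl-3a,4,5,7a-tetrahydro-1,3-benzodioxol-5-yl acetate
Product: 24 (1S,4S,5S,6R)-4,5-dihydroxy-3-[(5E)-7-hydroxy-7-methyl-3-methylideneoct-5-en-1-yn-1-yl]-6-methoxycyclohex-2-en-1-yl acetate (target)
Conditions: AcOH/H2O/THF (3:1:1), 40 °C
Reagents that add atoms: none
Why: Acid-catalysed hydrolysis of the cis-fused dioxolane with dilute acetic acid releases the C5/C6 diol; the acetate has no vicinal free hydroxyl to migrate to, and the weak acid is chosen to spare the tertiary allylic alcohol.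

## Compound list

1 | L-arabinose | O=C[C@H](O)[C@@H](O)[C@@H](O)CO | starting material
2 | 3,4-O-isopropylidene-L-arabinopyranose (anomeric mixture) | OC1[C@H](O)[C@H]2OC(C)(C)O[C@H]2CO1 | intermediate
3 | 4-O-formyl-2,3-O-isopropylidene-aldehydo-L-erythrose (not isolated) | O=C[C@H]1OC(C)(C)O[C@H]1COC=O | intermediate
4 | 2,3-O-isopropylidene-L-erythrofuranose (anomeric mixture) | OC1OC[C@@H]2OC(C)(C)O[C@H]12 | intermediate
5 | [(4S,5R)-2,2-dimethyl-5-vinyl-1,3-dioxolan-4-yl]methanol | C=C[C@H]1OC(C)(C)O[C@H]1CO | intermediate
6 | (4R,5R)-2,2-dimethyl-5-vinyl-1,3-dioxolane-4-carbaldehyde | C=C[C@H]1OC(C)(C)O[C@H]1C=O | intermediate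
7 | 1-[(4S,5R)-2,2-dimethyl-5-vinyl-1,3-dioxolan-4-yl]but-3-en-1-ol (carbinol epimers) | C=C[C@H]1OC(C)(C)O[C@H]1C(O)CC=C | intermediate
8 | (3aS,7aR)-2,2-dimethyl-3a,4,5,7a-tetrahydro-1,3-benzodioxol-4-ol (C4 epimers) | OC1CC=C[C@H]2OC(C)(C)O[C@@H]12 | intermediate
9 | (3aR,7aR)-2,2-dimethyl-3a,7a-dihydro-1,3-benzodioxol-4(5H)-one | O=C1CC=C[C@H]2OC(C)(C)O[C@@H]12 | intermediate
10 | potassium (3aR,7aR)-2,2-dimethyl-3a,7a-dihydro-1,3-benzodioxol-4-olate (dienolate of 9, not isolated) | [K+].[O-]C1=CC=C[C@H]2OC(C)(C)O[C@@H]12 | intermediate
11 | (3aR,7aR)-2,2-dimethyl-3a,7a-dihydro-1,3-benzodioxol-4-yl trifluoromethanesulfonate | FC(F)(F)S(=O)(=O)OC1=CC=C[C@H]2OC(C)(C)O[C@@H]12 | intermediate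
12 | ethynyl(trimethyl)silane | C#C[Si](C)(C)C | starting material
13 | {[(3aS,7aR)-2,2-dimethyl-3a,7a-dihydro-1,3-benzodioxol-4-yl]ethynyl}(trimethyl)silane | C[Si](C)(C)C#CC1=CC=C[C@H]2OC(C)(C)O[C@@H]12 | intermediate
14 | (3aR,4S,5S,7aS)-2,2-dimethyl-7-[(trimethylsilyl)ethynyl]-3a,4,5,7a-tetrahydro-1,3-benzodioxole-4,5-diol | C[Si](C)(C)C#CC1=C[C@H](O)[C@H](O)[C@@H](OC(C)(C)O2)[C@H]12 | intermediate
15 | (3aR,4R,5S,7aS)-5-{[tert-butyl(dimethyl)silyl]oxy}-2,2-dimethyl-7-[(trimethylsilyl)ethynyl]-3a,4,5,7a-tetrahydro-1,3-benzodioxol-4-ol | C[Si](C)(C)C#CC1=C[C@H](O[Si](C)(C)C(C)(C)C)[C@H](O)[C@@H](OC(C)(C)O2)[C@H]12 | intermediate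
16 | tert-butyl{[(3aS,4R,5S,7aS)-4-methoxy-2,2-dimethyl-7-[(trimethylsilyl)ethynyl]-3a,4,5,7a-tetrahydro-1,3-benzodioxol-5-yl]oxy}dimethylsilane | C[Si](C)(C)C#CC1=C[C@H](O[Si](C)(C)C(C)(C)C)[C@H](OC)[C@@H](OC(C)(C)O2)[C@H]12 | intermediate
17 | (3aS,4S,5S,7aS)-7-ethynyl-4-methoxy-2,2-dimethyl-3a,4,5,7a-tetrahydro-1,3-benzodioxol-5-ol | C#CC1=C[C@H](O)[C@H](OC)[C@@H](OC(C)(C)O2)[C@H]12 | intermediate
18 | (3aS,4S,5S,7aS)-7-(bromoethynyl)-4-methoxy-2,2-dimethyl-3a,4,5,7a-tetrahydro-1,3-benzodioxol-5-ol | BrC#CC1=C[C@H](O)[C@H](OC)[C@@H](OC(C)(C)O2)[C@H]12 | intermediate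
19 | 2-methylbut-3-yn-2-ol | C#CC(C)(C)O | starting material
20 | (3E)-2-methyl-4-(4,4,5,5-tetramethyl-1,3,2-dioxaborolan-2-yl)but-3-en-2-ol | CC(C)(O)/C=C/B1OC(C)(C)C(C)(C)O1 | intermediate
21 | propadiene | C=C=C | starting material
22 | (3aS,4S,5S,7aS)-7-[(5E)-7-hydroxy-7-methyl-3-methylideneoct-5-en-1-yn-1-yl]-4-methoxy-2,2-dimethyl-3a,4,5,7a-tetrahydro-1,3-benzodioxol-5-ol | C=C(C#CC1=C[C@H](O)[C@H](OC)[C@@H](OC(C)(C)O2)[C@H]12)C/C=C/C(C)(C)O | intermediate
23 | (3aS,4S,5S,7aS)-7-[(5E)-7-hydroxy-7-methyl-3-methylideneoct-5-en-1-yn-1-yl]-4-methoxy-2,2-dimethyl-3a,4,5,7a-tetrahydro-1,3-benzodioxol-5-yl acetate | C=C(C#CC1=C[C@H](OC(C)=O)[C@H](OC)[C@@H](OC(C)(C)O2)[C@H]12)C/C=C/C(C)(C)O | intermediate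
24 | (1S,4S,5S,6R)-4,5-dihydroxy-3-[(5E)-7-hydroxy-7-methyl-3-methylideneoct-5-en-1-yn-1-yl]-6-methoxycyclohex-2-en-1-yl acetate (CNP0546270.2) | C=C(C#CC1=C[C@H](OC(C)=O)[C@H](OC)[C@@H](O)[C@H]1O)C/C=C/C(C)(C)O | target

## Step count and risks

Total step count: 18. Longest linear sequence: 17 steps (steps 1–14 and 16–18); step 15 is a one-step side branch.

**Step 16 (key step, proposed new method).** Most likely failure: transmetalation overtakes allene insertion, so the alkynyl and alkenyl groups couple directly, or the bromoalkyne is consumed by reductive homocoupling; both follow from the high reactivity of the alkynylpalladium bromide. Fallback by known chemistry, setting out from 20 and 17: a palladium-catalysed allyl–alkenyl Suzuki–Miyaura coupling of 20 with 2,3-dibromopropene at its allylic C–Br bond gives (3E)-6-bromo-2-methylhepta-3,6-dien-2-ol F1. A Sonogashira coupling of F1 with terminal alkyne 17 (Pd(PPh3)4, CuI, Et3N) then forms C8–C9 and rejoins the route at 22.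

**Step 8.** Most likely failure: base-induced vinylogous loss of the C5 acetonide oxygen from the dienolate, which aromatises the ring, or prior drift of 9 into the conjugated enone, which would then be deprotonated at C6. Fallback from 9: 1,2-addition of lithium (trimethylsilyl)acetylide in the presence of CeCl3 gives (3aR,7aR)-2,2-dimethyl-4-[(trimethylsilyl)ethynyl]-3a,4,5,7a-tetrahydro-1,3-benzodioxol-4-ol F2. Syn-dehydration with the Burgess reagent toward the allylic C2 methylene then gives the conjugated dienyne and rejoins the route at 13, with no enolate formed.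

**Step 10.** Most likely failure: loss of site selectivity between the two ring double bonds, or Diels–Alder dimerisation of the electron-rich dienyne before it is oxidised. Fallback from 11, which is the direct analogue of the well-behaved halodiene acetonides:
- Dihydroxylation of 11 gives (3aR,4S,5S,7aR)-4,5-dihydroxy-2,2-dimethyl-3a,4,5,7a-tetrahydro-1,3-benzodioxol-7-yl trifluoromethanesulfonate F3.
- Silylation as in step 11 gives its 5-O-tert-butyldimethylsilyl ether F4.
- Methylation as in step 12 gives the 4-O-methyl ether F5.
- Sonogashira coupling of F5 with 12 rejoins the route at 16.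

**Step 11.** Most likely failure: incomplete discrimination between the two hydroxyls, leading to the regioisomeric or bis-silyl ether. Fallback from 14, using stereoelectronic instead of steric control:
- Trimethyl orthoacetate and a trace of acid give the cyclic methyl orthoacetate of 14 F6.
- Brief aqueous acetic acid opens F6 to the ester on the pseudoaxial allylic oxygen, the C3 monoacetate of 14 F7.
- Methyl triflate with 2,6-di-tert-butyl-4-methylpyridine methylates C4–OH without acyl migration, giving the C3 acetate C4 methyl ether F8.
- K2CO3 in methanol removes the acetate and the alkynyl silyl group and rejoins the route at 17.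

**Step 18.** Most likely failure: acid-promoted ionisation of the tertiary allylic alcohol (dehydration or allylic shift) before the dioxolane is fully hydrolysed. Fallback from 17, in which the diol is released before the chain exists:
- Acetylation gives (3aS,4S,5S,7aS)-7-ethynyl-4-methoxy-2,2-dimethyl-3a,4,5,7a-tetrahydro-1,3-benzodioxol-5-yl acetate F9.
- Aqueous acid gives (1S,4S,5S,6R)-3-ethynyl-4,5-dihydroxy-6-methoxycyclohex-2-en-1-yl acetate F10.
- Bromination as in step 14 gives (1S,4S,5S,6R)-3-(bromoethynyl)-4,5-dihydroxy-6-methoxycyclohex-2-en-1-yl acetate F11.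
- The coupling of step 16 applied to F11 with 21 and 20 rejoins the route at 24. The cost is that the allylic acetate and a free diol then pass through the palladium step.

## Further compounds

F1 | step 16 | (3E)-6-bromo-2-methylhepta-3,6-dien-2-ol | C=C(Br)C/C=C/C(C)(C)O
F2 | step 8 | (3aR,7aR)-2,2-dimethyl-4-[(trimethylsilyl)ethynyl]-3a,4,5,7a-tetrahydro-1,3-benzodioxol-4-ol (C4 epimers) | C[Si](C)(C)C#CC1(O)CC=C[C@H]2OC(C)(C)O[C@@H]12
F3 | step 10 | (3aR,4S,5S,7aR)-4,5-dihydroxy-2,2-dimethyl-3a,4,5,7a-tetrahydro-1,3-benzodioxol-7-yl trifluoromethanesulfonate | FC(F)(F)S(=O)(=O)OC1=C[C@H](O)[C@H](O)[C@@H](OC(C)(C)O2)[C@H]12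
F4 | step 10 | 5-O-tert-butyldimethylsilyl ether of F3 | FC(F)(F)S(=O)(=O)OC1=C[C@H](O[Si](C)(C)C(C)(C)C)[C@H](O)[C@@H](OC(C)(C)O2)[C@H]12
F5 | step 10 | 4-O-methyl ether of F4 | FC(F)(F)S(=O)(=O)OC1=C[C@H](O[Si](C)(C)C(C)(C)C)[C@H](OC)[C@@H](OC(C)(C)O2)[C@H]12
F6 | step 11 | cyclic methyl orthoacetate of diol 14 (orthoester carbon as a mixture) | C[Si](C)(C)C#CC1=C[C@@H]2OC(C)(OC)O[C@@H]2[C@H]3OC(C)(C)O[C@@H]13
F7 | step 11 | C3 monoacetate of 14 | C[Si](C)(C)C#CC1=C[C@H](OC(C)=O)[C@H](O)[C@@H](OC(C)(C)O2)[C@H]12
F8 | step 11 | C3 acetate C4 methyl ether of 14 | C[Si](C)(C)C#CC1=C[C@H](OC(C)=O)[C@H](OC)[C@@H](OC(C)(C)O2)[C@H]12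
F9 | step 18 | (3aS,4S,5S,7aS)-7-ethynyl-4-methoxy-2,2-dimethyl-3a,4,5,7a-tetrahydro-1,3-benzodioxol-5-yl acetate | C#CC1=C[C@H](OC(C)=O)[C@H](OC)[C@@H](OC(C)(C)O2)[C@H]12
F10 | step 18 | (1S,4S,5S,6R)-3-ethynyl-4,5-dihydroxy-6-methoxycyclohex-2-en-1-yl acetate | C#CC1=C[C@H](OC(C)=O)[C@H](OC)[C@@H](O)[C@H]1O
F11 | step 18 | (1S,4S,5S,6R)-3-(bromoethynyl)-4,5-dihydroxy-6-methoxycyclohex-2-en-1-yl acetate | BrC#CC1=C[C@H](OC(C)=O)[C@H](OC)[C@@H](O)[C@H]1O
A1 | alternative 1 | 2-[(5E)-7-hydroxy-7-methyl-3-methylideneoct-5-en-1-yn-1-yl]-4,4-dimethoxycyclohexa-2,5-dien-1-one | C=C(C#CC1=CC(OC)(OC)C=CC1=O)C/C=C/C(C)(C)O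
A2 | alternative 1 | 3-[(5E)-7-hydroxy-7-methyl-3-methylideneoct-5-en-1-yn-1-yl]-5,5-dimethoxy-7-oxabicyclo[4.1.0]hept-3-en-2-one (cis-epoxide, one enantiomer) | C=C(C#CC1=CC(OC)(OC)[C@@H]2[C@@H](O2)C1=O)C/C=C/C(C)(C)O
A3 | alternative 2 | (2Z)-4-{[tert-butyl(dimethyl)silyl]oxy}-2-[(5E)-7-hydroxy-7-methyl-3-methylideneoct-5-en-1-yn-1-yl]-5-methoxyhex-2-enedial | O=C/C(C#CC(=C)C/C=C/C(C)(C)O)=C\[C@H](O[Si](C)(C)C(C)(C)C)[C@H](OC)C=O
A4 | alternative 2 | C3 tert-butyldimethylsilyl ether of the deacetyl target | C=C(C#CC1=C[C@H](O[Si](C)(C)C(C)(C)C)[C@H](OC)[C@@H](O)[C@H]1O)C/C=C/C(C)(C)O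
A5 | alternative 3 | methyl 6-deoxy-3,4-O-isopropylidene-2-O-methyl-β-L-arabino-hex-5-enopyranoside (galacto-derived enol ether) | CO[C@H]1OC(=C)[C@@H]2OC(C)(C)O[C@@H]2[C@H]1OC
A6 | alternative 3 | 3-hydroxy-4-methoxy-5,6-O-isopropylidenecyclohexanone (target numbering) | O=C1C[C@H](O)[C@H](OC)[C@@H](OC(C)(C)O2)[C@H]12
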